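## The problem

The target 15 is a flavanone. Ring A, a resorcinol-type arene with a free hydroxyl at C7, is fused through C4a and C8a to the dihydropyranone ring C, and C2 of ring C carries ring B, a 4-hydroxyphenyl group with a prenyl group on each carbon next to the hydroxyl. C2 is the only stereocentre and must be S. Nothing else in the molecule can relay chirality to it, so it has to come from a chiral catalyst, and any further centre made on the way (C4 in this plan) is a passenger to be erased. Once the C4 ketone is present, C2 is fragile: base opens ring C by E1cB expulsion of the O1 phenoxide to the 2'-hydroxychalcone, and a free 4'-phenoxide offers a second, quinone-methide route to the same loss. Ketone and free phenols should therefore appear late and under buffered conditions. The prenyl groups rule out hydrogenation, hydrogenolysis, strong acids and unselective oxidants (their ArCH2–CH= positions are doubly activated). Each also sits ortho to the C4' hydroxyl, so a free phenol would add to a protonated prenyl group and close a 2,2-dimethylchroman. Placing two linear prenyl groups beside one phenol oxygen is a regiochemical task of its own (C- against O-alkylation, linear against reverse prenyl). The feature that opens the molecule is that ring C consists of two polarity-matched halves. O1–C8a–C4a–C4 is the heterodiene of a ring A ortho-quinone methide at the salicylaldehyde oxidation level, with the C7 oxygen para to C4a to stabilise charge at C4. C2–C3 is the vinyl group of a ring B styrene, whose C4' oxygen makes C3 nucleophilic and C2 the cationic centre that O1 captures.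

## Retrosynthesis

**15 from 14.** The two O–Si bonds of bis-silyl flavanone 14 are cut last. Silyl ethers are preferred to MOM, benzyl or methyl ethers because fluoride removes them near neutrality; acid, hydrogenolysis or boron halides would all attack the prenyl groups or the ortho-prenylphenol. The skeleton of 14 is no simpler, but with both phenols masked the ring-opening and chroman-forming pathways stay closed throughout the route. The forward step must cleave two aryl silyl ethers without generating enough phenoxide to open ring C.

**14 from 13 from 12.** No skeletal bond is cut; the C4 carbonyl is traced to the C4 hydroxyl of 13 and that to the C4 methoxy group of 12. The neighbouring choice, a flavan with no oxygen at C4, would need a benzylic C–H oxidation that cannot tell C4 from C2 or from the four ArCH2 positions of the prenyl groups. A heterodiene at the aldehyde level puts the oxygen at C4 from the start. Compound 12 has no ketone, so C2 cannot racemise by ring opening. The forward steps must ionise the C4–OMe bond without breaking O1–C2 and then oxidise with a reagent that ignores the prenyl alkenes.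

**12 from 3 and 10.** The O1–C2 and C3–C4 bonds are cut together, which is the retron of an inverse-demand hetero-Diels–Alder reaction of methoxy ortho-quinone methide 11, formed in the flask from acetal 3, with styrene 10. Cutting O1–C2 alone (the chalcone oxa-Michael closure) gives a reversible reaction that is hard to hold under enantiocontrol. Cutting only the C2–aryl bond (aryl conjugate addition to a chromone) forms one bond and needs an organometallic on the diprenyl arene. The double cut splits 12 into two arenes of similar size and forms ring C, two bonds and both stereocentres at once. It asks for facial control at C2 by a chiral acid, preference for the styrene over two prenyl alkenes, and acidity that the aryl silyl ethers survive.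

**3 from 2 from 1.** The two C–OMe bonds of the acetal and the O–Si bond are cut, leading to commercial 2,4-dihydroxybenzaldehyde 1. The acetal is preferred to the aldehyde 2 as the cycloaddition partner because acid ionises it to the oxocarbenium ion without releasing water. The hydrogen bond between the 2-OH and the formyl group lets the 4-OH be silylated alone.

**10 from 8 and 9; 8 from 7; 7 from 4 and 5 by way of 6.** The aryl–vinyl bond is cut to aryl iodide 8 and tributyl(vinyl)stannane 9, and the O–Si bond to phenol 7. The two aryl–prenyl bonds are then cut one after the other, first to mono-prenyl phenol 6 and then to 4-iodophenol 4, each cut releasing one equivalent of prenyl bromide 5. The neighbouring cut, cross-coupling of a prenylboron reagent onto a 2,6-dihalophenol derivative, would require a protecting group that survives aqueous base. A silyl ether of so acidic a phenol is too labile for that. It would also leave the linear/reverse prenyl ratio to the ligand. Phenoxide ortho-C-alkylation gives the linear groups directly from two commodity chemicals, at the price of moderate selectivity and of two equivalents of the halide. The iodide then serves as the handle for a base-free vinylation.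

## Roads not taken

Alternative 1: Ring B is built last from acyclic carbon by cutting the C2'–C3' and C5'–C6' bonds. In the forward direction the symmetric ketone A2 (2,10-dimethylundeca-2,9-dien-6-one) condenses at both alpha carbons with the chromone-substituted vinamidinium salt A3 under KOtBu and aromatises to the phenol of flavone A1.
- Merits: both prenyl groups arrive in the right place and in linear form by construction, with no aromatic prenylation or cross-coupling. In this respect the road is better than the chosen plan, whose step 3 is only moderately selective.
- Weak points: the key step gives an achiral flavone, so the only stereocentre is still to be made. That needs an enantioselective conjugate reduction of the hindered C2=C3 bond of A1 that spares two prenyl alkenes, which excludes catalytic hydrogenation. A3 needs its own multi-step preparation, and the chromone ring is prone to opening by alkoxide. The MOM group must finally be removed by acid next to an ortho-prenylphenol on the way to 15.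
- Comparison: the chosen plan sets C2 in the event that closes ring C and ends with fluoride instead of acid. Against the clean prenyl placement of A1 it sets a short, modest alkylation of a cheap phenol.

Alternative 2: The C2–C3 bond is cut and ring C is closed by a Petasis–Ferrier rearrangement. The methylene benzodioxine A5, made by methylenation of benzodioxinone A6 with Cp2TiMe2, would be treated with an enantiopure aluminium Lewis acid from Me3Al and a 3,3'-disubstituted BINOL. Cleavage of the C2–O3 acetal bond gives an aryl oxocarbenium ion tethered to an aluminium enolate, whose carbon closes on C2 to give bis-silyl flavanone A4, identical with 14.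
- Merits: the ketone arrives at the right oxidation level, so steps 7 and 8 of the chosen route would be unnecessary. That is a real saving of two steps after the key step, with the same protecting groups.
- Weak points: the stereocentre of A5 is lost on ionisation and the oxocarbenium carbon is planar. Enantioselectivity would have to come from a stoichiometric chiral aluminium counter-ion steering the collapse of a short-lived tethered ion pair, for which no asymmetric version is established. The product is a β-aryloxy ketone exposed to a Lewis acid, so it is open to retro-oxa-Michael racemisation. Making A6 and methylenating it spends at the front the steps saved at the end.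
- Comparison: both roads rest on unproven enantiocontrol. The chosen plan sets against the shorter end game an intermolecular, catalytic stereo-determining event of a type where chiral acids are established, and a product 12 that cannot racemise by ring opening under the conditions that form it.

Alternative 3: The O1–C8a aryl ether bond is cut. The anti diol A8 would cyclise by copper-catalysed intramolecular O-arylation (CuI, 1,10-phenanthroline, Cs2CO3). The C2 hydroxyl displaces the bromide at C8a to give cis-flavan-4-ol A7, and C4 oxidation and MOM removal would then give 15.
- Merits: both carbinol centres come from well-established asymmetric carbonyl chemistry. The C2–O bond is never broken, so C2 cannot scramble in the ring closure. Only the C2 hydroxyl can form a six-membered ring. In certainty of stereocontrol this road is better than the chosen plan.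
- Weak points: it is linear and longer. Two stereocentres are installed separately and one is then destroyed. The closure needs hot carbonate with two benzylic alcohols present. The MOM ethers force an acidic end game next to an ortho-prenylphenol and on a flavanone.
- Comparison: the chosen plan is convergent, makes both ring C bonds in one step and finishes with buffered fluoride. It pays with an enantioselective step that must be developed, where this road would mostly need execution.

Key step: step 6

Assumption: the absolute sense of induction of the chiral acid cannot be predicted with confidence. Whichever antipode of the acid delivers the 2S series would be used.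

## Route

Step 1
Reactants: 1 2,4-dihydroxybenzaldehyde
Product: 2 4-(tert-butyldimethylsilyloxy)-2-hydroxybenzaldehyde
Conditions: TBSCl (1.05 equiv), imidazole, CH2Cl2, 0 °C
Reagents that add atoms: tert-butyldimethylsilyl chloride, CC(C)(C)[Si](C)(C)Cl
Why: Silyl ether formation; the 2-OH is tied in a hydrogen bond to the formyl oxygen and is the more hindered, so one equivalent of silyl chloride at 0 °C should react at the 4-OH only.

Step 2
Reactants: 2 4-(tert-butyldimethylsilyloxy)-2-hydroxybenzaldehyde
Product: 3 5-(tert-butyldimethylsilyloxy)-2-(dimethoxymethyl)phenol
Conditions: HC(OMe)3, MeOH, pyridinium p-toluenesulfonate (cat.), rt; then Et3N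
Reagents that add atoms: trimethyl orthoformate, COC(OC)OC; methanol, CO
Why: Acid-catalysed acetalisation with the orthoformate as water scavenger (the aldehyde oxygen leaves as methyl formate); the weak pyridinium acid should not cleave the aryl silyl ether, and the amine quench with no silica chromatography should keep the ionisable ortho-hydroxybenzyl acetal intact.

Step 3
Reactants: 4 4-iodophenol; 5 prenyl bromide (1-bromo-3-methylbut-2-ene)
Product: 7 4-iodo-2,6-bis(3-methylbut-2-en-1-yl)phenol, via 4-iodo-2-prenylphenol 6 (not isolated)
Conditions: NaH (2.2 equiv), 5 (2.2 equiv, in two portions), toluene, 0 °C to rt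
Reagents that add atoms: prenyl bromide (second equivalent of 5), CC(C)=CCBr
Why: Twofold ortho-C-alkylation of a phenoxide, which consumes two equivalents of 5: in toluene the sodium phenoxide reacts as a tight ion-pair aggregate with its oxygen shielded, so an ortho carbon attacks the primary carbon of 5 in SN2 fashion (linear prenyl), the para position being blocked by iodine, and the dienone tautomerises to mono-prenyl phenol 6. The second equivalent of NaH deprotonates 6 in the flask and the second equivalent of 5 alkylates the remaining ortho carbon in the same way to give 7. Unreacted 6 is the expected main by-product and can be resubmitted.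

Step 4
Reactants: 7 4-iodo-2,6-bis(3-methylbut-2-en-1-yl)phenol
Product: 8 tert-butyl[4-iodo-2,6-bis(3-methylbut-2-en-1-yl)phenoxy]dimethylsilane
Conditions: TBSCl, imidazole, 4-(dimethylamino)pyridine (cat.), DMF, 40 °C
Reagents that add atoms: tert-butyldimethylsilyl chloride, CC(C)(C)[Si](C)(C)Cl
Why: Silyl ether formation on a 2,6-dialkylphenol whose flanking groups are only CH2 units, so gentle warming should suffice; the ether later keeps the phenol from adding to a protonated prenyl group.

Step 5
Reactants: 8 tert-butyl[4-iodo-2,6-bis(3-methylbut-2-en-1-yl)phenoxy]dimethylsilane; 9 tributyl(vinyl)stannane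
Product: 10 tert-butyl[4-ethenyl-2,6-bis(3-methylbut-2-en-1-yl)phenoxy]dimethylsilane
Conditions: Pd(PPh3)4 (5 mol%), BHT (trace), toluene, 90 °C
Reagents that add atoms: none
Why: Migita–Kosugi–Stille coupling: zerovalent palladium inserts into the unhindered C–I bond, the vinyl group is transferred from tin and reductive elimination gives the styrene. The neutral, base-free medium leaves the aryl silyl ether alone and the isolated trisubstituted alkenes do not take part.

Step 6
Reactants: 3 5-(tert-butyldimethylsilyloxy)-2-(dimethoxymethyl)phenol; 10 tert-butyl[4-ethenyl-2,6-bis(3-methylbut-2-en-1-yl)phenoxy]dimethylsilane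
Product: 12 (2S,4S)-cis-4-methoxyflavan bis-silyl ether, via methoxy ortho-quinone methide 11 (not isolated)
Conditions: imidodiphosphorimidate acid HN[P(=NSO2CF3)(O2C20H10Ar2)]2, Ar = 3,5-(CF3)2C6H3 (3 mol%; the antipode that gives the 2S,4S flavan), 5 Å MS, toluene, −40 °C
Reagents that add atoms: none
Why: Proposed new method: the confined acid protonates an acetal oxygen of 3 and methanol leaves, giving the oxocarbenium ion that is the O-protonated form of methoxy ortho-quinone methide 11, held as a contact ion pair with the phenolic OH hydrogen-bonded to the chiral anion. The terminal carbon of styrene 10 attacks C4 and the para-silyloxybenzylic cation formed at C2 is captured by the phenolic oxygen, an asynchronous inverse-demand hetero-Diels–Alder reaction that forms C3–C4 and O1–C2 and closes ring C by [4+2] closure (in its stepwise limit a 6-exo-trig attack of O1 on the quinoid benzylic cation). The closest known reaction type is the acid-catalysed [4+2] cycloaddition of ortho-quinone methides, generated from salicylaldehyde acetals or ortho-hydroxybenzyl alcohols, with styrenes, which has chiral phosphoric acid versions; enantiocontrol over an acetal-derived methoxy quinone methide in an intermolecular reaction is the untested part. C4 is set in the C–C bond-forming event, where the chiral anion shields one face of the oxocarbenium carbon, and C2 is set relative to C4 by closure through a chair-like transition state with aryl and methoxy groups both pseudo-equatorial (2,4-cis), so its absolute configuration is relayed from the anion. The step needs facial selectivity and preference for the styrene over the two prenyl alkenes: the para-oxygenated styrene is the stronger π-nucleophile and leads to a benzylic cation where a prenyl group would give only a tertiary alkyl cation, and the silyl ether keeps the ring B oxygen from adding to a prenyl group. The C7 silyloxy group para to C4a stabilises the heterodiene, the sieves take up methanol, and 3 and 10 are mixed cold before the acid is added to limit cationic oligomerisation of 10. Any trans isomer is removed by chromatography before step 8, because a trans product with the same C4 configuration would end as the 2R ketone.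

Step 7
Reactants: 12 (2S,4S)-cis-4-methoxyflavan bis-silyl ether
Product: 13 (2S)-flavan-4-ol bis-silyl ether (C4 epimers)
Conditions: p-toluenesulfonic acid monohydrate (5 mol%), THF/H2O 4:1, rt
Reagents that add atoms: water, O
Why: Acid-catalysed SN1 solvolysis of an activated benzylic ether: loss of methanol gives the C4 cation, stabilised by the para C7 silyloxy group and the ortho ring oxygen, and water captures it. C2 is not involved because O1 is an aryl ether oxygen far less basic than the methoxy group, and the C4 epimer ratio is irrelevant; the reaction is stopped once 12 is consumed to limit loss of a C3 proton to the flav-3-ene.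

Step 8
Reactants: 13 (2S)-flavan-4-ol bis-silyl ether (C4 epimers)
Product: 14 (S)-7-(tert-butyldimethylsilyloxy)-2-[4-(tert-butyldimethylsilyloxy)-3,5-bis(3-methylbut-2-en-1-yl)phenyl]chroman-4-one
Conditions: Dess–Martin periodinane, NaHCO3, CH2Cl2, 0 °C to rt
Reagents that add atoms: none
Why: Dess–Martin oxidation of a secondary benzylic alcohol; both C4 epimers converge on one ketone, the bicarbonate takes up the acetic acid released so that the C4 alcohol is not ionised, and prenyl alkenes and aryl silyl ethers are inert to the periodinane.

Step 9
Reactants: 14 (S)-7-(tert-butyldimethylsilyloxy)-2-[4-(tert-butyldimethylsilyloxy)-3,5-bis(3-methylbut-2-en-1-yl)phenyl]chroman-4-one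
Product: 15 (S)-7-hydroxy-2-[4-hydroxy-3,5-bis(3-methylbut-2-en-1-yl)phenyl]chroman-4-one
Conditions: Bu4NF, AcOH (1:1), THF, 0 °C
Reagents that add atoms: none
Why: Fluoride cleavage of both aryl silyl ethers, driven by Si–F bond formation; acetic acid protonates the phenoxides as they form, so E1cB opening of ring C to the 2'-hydroxychalcone (the racemisation pathway of C2) should not be triggered, and the medium is far too weakly acidic to cyclise the ortho-prenylphenol.

## Compound list

1 | 2,4-dihydroxybenzaldehyde | O=Cc1ccc(O)cc1O | starting material
2 | 4-(tert-butyldimethylsilyloxy)-2-hydroxybenzaldehyde | O=Cc1ccc(O[Si](C)(C)C(C)(C)C)cc1O | intermediate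
3 | 5-(tert-butyldimethylsilyloxy)-2-(dimethoxymethyl)phenol | COC(OC)c1ccc(O[Si](C)(C)C(C)(C)C)cc1O | intermediate
4 | 4-iodophenol | Oc1ccc(I)cc1 | starting material
5 | prenyl bromide (1-bromo-3-methylbut-2-ene) | CC(C)=CCBr | starting material
6 | 4-iodo-2-(3-methylbut-2-en-1-yl)phenol, the mono-prenyl phenol (formed in the flask, not isolated) | CC(C)=CCc1cc(I)ccc1O | intermediate
7 | 4-iodo-2,6-bis(3-methylbut-2-en-1-yl)phenol | CC(C)=CCc1cc(I)cc(CC=C(C)C)c1O | intermediate
8 | tert-butyl[4-iodo-2,6-bis(3-methylbut-2-en-1-yl)phenoxy]dimethylsilane | CC(C)=CCc1cc(I)cc(CC=C(C)C)c1O[Si](C)(C)C(C)(C)C | intermediate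
9 | tributyl(vinyl)stannane | C=C[Sn](CCCC)(CCCC)CCCC | starting material
10 | tert-butyl[4-ethenyl-2,6-bis(3-methylbut-2-en-1-yl)phenoxy]dimethylsilane | C=Cc1cc(CC=C(C)C)c(O[Si](C)(C)C(C)(C)C)c(CC=C(C)C)c1 | intermediate
11 | (E)-3-(tert-butyldimethylsilyloxy)-6-(methoxymethylidene)cyclohexa-2,4-dien-1-one, the methoxy ortho-quinone methide, which reacts as its O-protonated oxocarbenium form (formed in the flask, not isolated) | CO/C=C1\C=CC(O[Si](C)(C)C(C)(C)C)=CC1=O | intermediate
12 | (2S,4S)-7-(tert-butyldimethylsilyloxy)-2-[4-(tert-butyldimethylsilyloxy)-3,5-bis(3-methylbut-2-en-1-yl)phenyl]-4-methoxychroman (2,4-cis) | CC(C)=CCc1cc([C@@H]2C[C@H](OC)c3ccc(O[Si](C)(C)C(C)(C)C)cc3O2)cc(CC=C(C)C)c1O[Si](C)(C)C(C)(C)C | intermediate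
13 | (2S)-7-(tert-butyldimethylsilyloxy)-2-[4-(tert-butyldimethylsilyloxy)-3,5-bis(3-methylbut-2-en-1-yl)phenyl]chroman-4-ol, mixture of C4 epimers | CC(C)=CCc1cc([C@@H]2CC(O)c3ccc(O[Si](C)(C)C(C)(C)C)cc3O2)cc(CC=C(C)C)c1O[Si](C)(C)C(C)(C)C | intermediate
14 | (S)-7-(tert-butyldimethylsilyloxy)-2-[4-(tert-butyldimethylsilyloxy)-3,5-bis(3-methylbut-2-en-1-yl)phenyl]chroman-4-one | CC(C)=CCc1cc([C@@H]2CC(=O)c3ccc(O[Si](C)(C)C(C)(C)C)cc3O2)cc(CC=C(C)C)c1O[Si](C)(C)C(C)(C)C | intermediate
15 | (S)-7-hydroxy-2-[4-hydroxy-3,5-bis(3-methylbut-2-en-1-yl)phenyl]chroman-4-one, the target abyssinone | CC(C)=CCc1cc([C@@H]2CC(=O)c3ccc(O)cc3O2)cc(CC=C(C)C)c1O | target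

## Step count and risks

Total: 9 steps. Longest linear sequence: 7 steps (steps 3 to 9, from 4-iodophenol 4). The ring A branch (steps 1 and 2) joins at step 6.

**Step 6, the key step and the one proposed new method.** The most likely failure is poor facial selectivity, because the chiral anion must control a stepwise addition and the configuration of C2 is only relayed through C4. Partial trans closure or acid-induced cationic oligomerisation of styrene 10 would add to the loss. The fallback uses known chemistry and gives up catalytic enantiocontrol in favour of resolution.
- It sets out from 3 and 10, which are combined under the known Lewis-acid catalysis (Sc(OSO2CF3)3, CH2Cl2, 0 °C) to give racemic cis-4-methoxyflavan bis-silyl ether F1.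
- The conditions of steps 7 and 8 then give the racemic flavan-4-ol F2 and the racemic bis-silyl flavanone F3.
- F3 is resolved kinetically by Noyori asymmetric transfer hydrogenation with RuCl(p-cymene)[TsNCH(Ph)CH(Ph)NH2] (the antipode that consumes the 2R ketone) and HCO2H/Et3N. This reduces the 2R enantiomer to the (2R,4R)-cis-flavan-4-ol F4, which is separated.
- The unreacted S ketone is 14, where the route is rejoined. Half of the material is sacrificed.

**Step 7.** Loss of the C3 proton from the C4 cation (elimination to the flav-3-ene) and Friedel–Crafts capture of the cation by electron-rich arenes may compete with hydration. The fallback changes the mechanism from ionisation to hydride abstraction. It sets out from 12 and uses DDQ in CH2Cl2/pH 7 buffer to cleave the electron-rich benzylic methyl ether oxidatively (oxocarbenium ion, water addition, loss of methanol). This gives 14 directly without passing through 13 and makes no new compound. The silyl ethers close the quinone-methide channel by which DDQ attacks free ortho-prenylphenols, but attack at the ArCH2–CH= positions would have to be watched.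

**Step 3.** O-alkylation, incomplete second alkylation and dienone by-products may hold the throughput down. The fallback replaces phenoxide alkylation by cross-coupling and comes back at 10, so steps 4 and 5 are not needed.
- It sets out from 4, which is brominated at both ortho positions (Br2, AcOH) to 2,6-dibromo-4-iodophenol F5.
- F5 is silylated to tert-butyl(2,6-dibromo-4-iodophenoxy)dimethylsilane F6.
- F6 is vinylated chemoselectively at the C–I bond with 9 (Pd(PPh3)4, toluene, 80 °C) to tert-butyl(2,6-dibromo-4-ethenylphenoxy)dimethylsilane F7.
- F7 undergoes a twofold Stille coupling with tributyl(3-methylbut-2-enyl)stannane (Pd[P(t-Bu)3]2, toluene, 80 °C), under neutral conditions that the labile silyl ether should tolerate, to give 10.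

**Step 2.** Acetal 3 may hydrolyse back to the aldehyde or lose methanol prematurely (self-ionisation assisted by the ortho phenol) during isolation and storage. The fallback avoids isolation. It sets out from 2, which is combined with trimethyl orthoformate and styrene 10 under the acid catalyst of step 6, so that 3 is formed and consumed in the same flask. The route is rejoined at 12 and no new compound is made. The three-component form of this cycloaddition is known with achiral Lewis acids.

## Further compounds

F1 | step 6 | racemic cis-4-methoxyflavan bis-silyl ether (racemate of 12, one enantiomer drawn) | CC(C)=CCc1cc([C@@H]2C[C@H](OC)c3ccc(O[Si](C)(C)C(C)(C)C)cc3O2)cc(CC=C(C)C)c1O[Si](C)(C)C(C)(C)C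
F2 | step 6 | racemic flavan-4-ol bis-silyl ether, C4 epimers | CC(C)=CCc1cc(C2CC(O)c3ccc(O[Si](C)(C)C(C)(C)C)cc3O2)cc(CC=C(C)C)c1O[Si](C)(C)C(C)(C)C
F3 | step 6 | racemic bis-silyl flavanone | CC(C)=CCc1cc(C2CC(=O)c3ccc(O[Si](C)(C)C(C)(C)C)cc3O2)cc(CC=C(C)C)c1O[Si](C)(C)C(C)(C)C
F4 | step 6 | (2R,4R)-cis-flavan-4-ol bis-silyl ether | CC(C)=CCc1cc([C@H]2C[C@@H](O)c3ccc(O[Si](C)(C)C(C)(C)C)cc3O2)cc(CC=C(C)C)c1O[Si](C)(C)C(C)(C)C
F0 | step 7 | none | none
F5 | step 3 | 2,6-dibromo-4-iodophenol | Oc1c(Br)cc(I)cc1Br
F6 | step 3 | tert-butyl(2,6-dibromo-4-iodophenoxy)dimethylsilane | CC(C)(C)[Si](C)(C)Oc1c(Br)cc(I)cc1Br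
F7 | step 3 | tert-butyl(2,6-dibromo-4-ethenylphenoxy)dimethylsilane | C=Cc1cc(Br)c(O[Si](C)(C)C(C)(C)C)c(Br)c1
F0 | step 2 | none | none
A1 | alternative 1 | 7-(methoxymethoxy)-4'-hydroxy-3',5'-diprenylflavone | CC(C)=CCc1cc(-c2cc(=O)c3ccc(OCOC)cc3o2)cc(CC=C(C)C)c1O
A2 | alternative 1 | 2,10-dimethylundeca-2,9-dien-6-one | CC(C)=CCCC(=O)CCC=C(C)C
A3 | alternative 1 | 2-[7-(methoxymethoxy)-4-oxochromen-2-yl]vinamidinium hexafluorophosphate | CN(C)C=C(C=[N+](C)C)c1cc(=O)c2ccc(OCOC)cc2o1.F[P-](F)(F)(F)(F)F
A4 | alternative 2 | (S)-bis-silyl flavanone, identical with 14 | CC(C)=CCc1cc([C@@H]2CC(=O)c3ccc(O[Si](C)(C)C(C)(C)C)cc3O2)cc(CC=C(C)C)c1O[Si](C)(C)C(C)(C)C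
A5 | alternative 2 | 7-(tert-butyldimethylsilyloxy)-2-[4-(tert-butyldimethylsilyloxy)-3,5-diprenylphenyl]-4-methylene-4H-1,3-benzodioxine | C=C1OC(c2cc(CC=C(C)C)c(O[Si](C)(C)C(C)(C)C)c(CC=C(C)C)c2)Oc2cc(O[Si](C)(C)C(C)(C)C)ccc12
A6 | alternative 2 | 7-(tert-butyldimethylsilyloxy)-2-[4-(tert-butyldimethylsilyloxy)-3,5-diprenylphenyl]-4H-1,3-benzodioxin-4-one | O=C1OC(c2cc(CC=C(C)C)c(O[Si](C)(C)C(C)(C)C)c(CC=C(C)C)c2)Oc2cc(O[Si](C)(C)C(C)(C)C)ccc12
A7 | alternative 3 | (2S,4S)-cis-flavan-4-ol, bis-MOM | CC(C)=CCc1cc([C@@H]2C[C@H](O)c3ccc(OCOC)cc3O2)cc(CC=C(C)C)c1OCOC
A8 | alternative 3 | (1S,3S)-anti-1-[2-bromo-4-(methoxymethoxy)phenyl]-3-[4-(methoxymethoxy)-3,5-diprenylphenyl]propane-1,3-diol | CC(C)=CCc1cc([C@@H](O)C[C@H](O)c2ccc(OCOC)cc2Br)cc(CC=C(C)C)c1OCOC
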